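## Analysis of the target

The target (15) is a C30 triterpenoid built from two trans-fused 2,2-dimethyloxepane/cyclohexene bicycles. Ring A (oxepan-3-one) is fused to ring B (cyclohexene), and ring C (cyclohexene) is fused to ring D (oxepan-3-ol). The bicycles are joined by the C12–C13 ethano bridge between the tetrasubstituted alkenes C10=C11 and C14=C15 (numbering C1–C24 of the acyclic squalene chain, used for all compounds below).

There are five stereocentres: C6 (S, quaternary, methyl), C7 (S, CH–O), C18 (S, CH–O), C19 (S, quaternary, methyl) and C22 (R, carbinol). The two bicycles are homochiral. Apart from the oxidation level at C3 (ketone) and C22 (alcohol), the molecule has a C2 axis through the midpoint of C12–C13.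

The route exploits one feature of each half. The oxygen on C7 is bound to C2, C6 is bound to C11, and the alkene sits at C10=C11. This is the imprint of a 2,3-oxirane, a 6,7-oxirane and a 10,11-alkene of an all-E chain that reacted in a row, and it occurs twice, in rings A/B and in rings D/C.

The hydroxyl on C22 is cis to the C19 methyl. That is the opposite of what anti opening of a 22,23-oxirane of the same sense as the 18,19-oxirane would leave, so the carbinol cannot be taken directly from such a relay.

The sensitive groups are the tertiary ether bonds O–C2 and O–C23, which ionise in acid, and the tetrasubstituted alkenes next to quaternary carbons, which migrate in acid.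

Four things make the synthesis hard:
- the seven-membered ethers, which compete with five- and six-membered closure;
- the quaternary carbons C6 and C19, bonded to fully substituted alkene carbons;
- the position of the two alkenes;
- telling apart two distant ends that are chemically alike.

## Retrosynthetic reasoning

**15 from 13 (no skeletal bond cut; hidden symmetry uncovered).** The halves differ only at C3 and C22, so 15 is the product of a single reduction of the C2-symmetric diketone 13. The two carbonyl groups of 13 are homotopic, so reducing either one gives the same compound. The forward step only has to stop after one hydride and choose the right face at C22. Passing through the ketone is needed in any case, because C22 is epimeric to what an oxirane relay delivers.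

**13 from 12.** The diketone comes from the C2-symmetric diol 12 by oxidation. This removes the two carbinol centres that carry the wrong sense and leaves the four ring-fusion centres untouched.

**12 from 10 (key disconnection).** Four bonds are cut at once: O–C2, C6–C11, C14–C19 and O–C23. All four rings open to the acyclic tetraepoxide 10. This cut copies the presumed biogenesis and turns a tetracycle with two quaternary centres into a linear chain whose stereocentres are all oxirane carbons. Cutting elsewhere leaves an oxepane or a quaternary carbon in the precursor. The forward reaction has to run two oxirane-to-oxirane-to-alkene relays, invert C6 and C19, and place the alkenes at C10=C11 and C14=C15 only. The last demand is why 10 carries silicon on C11 and C14: the cation at C10 or C15 then loses silicon rather than one of three kinds of proton.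

**10 from 9.** The eight C–O bonds of the four oxiranes are cut back to the four E-trisubstituted alkenes of hexaene 9. One chiral dioxirane catalyst has to set six stereocentres with the same sense. The silicon on C11 and C14 does a second job here, because it makes the central alkenes tetrasubstituted and crowded, so they should stay out of the epoxidation.

**9 from 6 and 7.** The C13–C14 bond (sp3–sp2) is cut. Borane 8, made from diene 7 with a dialkylborane, couples with vinyl iodide 6 with retention. An allyl–allyl union at C12–C13 was avoided because it can transpose and scramble the tetrasubstituted alkenes. Diene 7 comes from 6 and a vinyl-metal reagent, so both halves derive from one building block.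

**6 from 4.** The C10–CH3 bond and the C11–I bond are cut across the alkyne of 4. A syn addition of a methyl-metal reagent to the silylalkyne, followed by iodination, fixes the geometry the relay needs, with silicon cis to C9.

**4 from 1 and 2.** The C8–C9 bond is cut. The lithiated form 3 of silylpropyne 2 is alkylated by the allylic bromide 1, which brings the two E-configured or prochiral alkenes of each half ready-made.

## Alternatives that were turned down

Alternative 1: the textbook cut at C12–C13 into two bicyclic halves. The forward key step is a reductive homocoupling (or a sulfone alkylation and desulfonylation) of the bicyclic allylic bromide A1 to give 13.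
- The cut removes one unstrained sp3–sp3 bond and leaves the whole difficulty (oxepane, quaternary carbon, tetrasubstituted alkene) inside A1.
- A1 would itself need a relay cyclisation or a stepwise ring synthesis, plus adjustment of the oxidation level at C12.
- The allyl unit of A1 is flanked by the quaternary C6 and the fully substituted C10, so coupling at C12 competes with reaction through C10 and with simple reduction.
- The low-valent metals used for such couplings do not tolerate the ketone, which adds protecting steps.
- The end game would still need the same desymmetrisation.

Alternative 2: a cut at C10=C11 and C14=C15. The forward key step is a double ring-closing metathesis of tetraene A2 with the second-generation Grubbs catalyst, RuCl2(H2IMes)(PCy3)(=CHPh), to give 13.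
- Each closure joins two 1,1-disubstituted alkenes into a tetrasubstituted one, and one partner sits on a quaternary carbon. This is among the slowest cases of the reaction.
- The step sets no stereocentre and closes the easier rings B and C.
- A2 keeps both oxepanes and all four ring-fusion centres, which would have to be made by separate stereocontrolled chemistry, so the precursor is hardly simpler than the product.

Alternative 3: a cut at C6–C7 and C8–C9 (and C18–C19 and C16–C17). The forward key step is a double intramolecular Diels–Alder reaction of the bis(vinyl ether) bis(diene) A3, which would close rings A/B and D/C at once and give 13.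
- Diene and dienophile are both electron-rich, so neither normal nor inverse electron demand applies.
- The diene terminus C6 is fully substituted and has to bring a methyl group inside the s-cis form, at the cost of severe allylic strain.
- A five-atom tether that closes a seven-membered ring gives little entropic help.
- A3 is achiral, so nothing in the substrate controls the absolute configuration or the trans fusion.

Key step: step 6

Assumption: the L-fructose-derived enantiomer of the Shi ketone (1,2:4,5-di-O-isopropylidene-β-L-erythro-2,3-hexodiulo-2,6-pyranose) is taken as a purchasable catalyst.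

## Route

Step 1
Reactants: 1 geranyl bromide; 2 1-(trimethylsilyl)propyne
Product: 4 (E)-(6,10-dimethylundeca-5,9-dien-1-yn-1-yl)trimethylsilane, via lithiated propyne 3 (not isolated)
Conditions: 2, n-BuLi, THF, −78 to −20 °C; then 1, −78 to 20 °C
Reagents that add atoms: none
Why: Propargylic lithiation of a 1-silylpropyne and SN2 alkylation by a primary allylic bromide form C8–C9. The silyl group blocks the alkyne terminus and favours the propargylic over the allenic product, and the E-alkene of 1 is not touched.

Step 2
Reactants: 4 (E)-(6,10-dimethylundeca-5,9-dien-1-yn-1-yl)trimethylsilane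
Product: 6 [(1E,5E)-1-iodo-2,6,10-trimethylundeca-1,5,9-trien-1-yl]trimethylsilane, via vinylmagnesium bromide 5 (not isolated)
Conditions: MeMgBr (3 equiv), Ni(acac)2 (10 mol %), AlMe3 (10 mol %), THF, 20 °C; then I2, THF, −78 to 0 °C
Reagents that add atoms: methylmagnesium bromide, C[Mg]Br; iodine, [I][I]
Why: Nickel-catalysed syn-carbomagnesiation of a 1-silylalkyne puts methyl on C10 and magnesium on the silicon-bearing C11, so that silicon is cis to C9 in the kinetic adduct 5, and iodinolysis keeps this geometry. The quench is made as soon as 4 is consumed because alpha-silyl vinylmagnesium species can isomerise; the trisubstituted alkenes are inert.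

Step 3
Reactants: 6 [(1E,5E)-1-iodo-2,6,10-trimethylundeca-1,5,9-trien-1-yl]trimethylsilane
Product: 7 trimethyl[(3Z,7E)-4,8,12-trimethyltrideca-1,3,7,11-tetraen-3-yl]silane
Conditions: CH2=CHMgBr, Pd(PPh3)4 (5 mol %), THF, 20 °C
Reagents that add atoms: vinylmagnesium bromide, C=C[Mg]Br
Why: Kumada coupling of a vinyl iodide proceeds with retention of the alkene geometry, and 6 holds nothing else that a Grignard reagent attacks. The vinyl group supplies C12 and C13.

Step 4
Reactants: 7 trimethyl[(3Z,7E)-4,8,12-trimethyltrideca-1,3,7,11-tetraen-3-yl]silane; 6 [(1E,5E)-1-iodo-2,6,10-trimethylundeca-1,5,9-trien-1-yl]trimethylsilane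
Product: 9 (6E,10Z,14Z,18E)-11,14-bis(trimethylsilyl)squalene, via B-alkyl-9-BBN 8 (not isolated)
Conditions: 7, 9-BBN-H, THF, 0 to 20 °C; then 6, Pd(dppf)Cl2 (5 mol %), AsPh3, Cs2CO3, DMF/THF/H2O, 20 to 50 °C
Reagents that add atoms: none
Why: 9-BBN-H picks the only monosubstituted alkene and puts boron on the terminal C13, and the B-alkyl Suzuki–Miyaura coupling with a second molecule of 6 forms C13–C14 with retention. Both halves come from one iodide, so the C2-symmetric chain is assembled without allyl transposition or loss of geometry.

Step 5
Reactants: 9 (6E,10Z,14Z,18E)-11,14-bis(trimethylsilyl)squalene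
Product: 10 (3S,6S,7S,18S,19S,22S)-2,3:6,7:18,19:22,23-tetraepoxide of 9
Conditions: L-fructose-derived Shi ketone (0.3 equiv per alkene), Oxone (2KHSO5·KHSO4·K2SO4), K2CO3, Bu4NHSO4, MeCN/CH2(OMe)2, aq Na2B4O7/Na2EDTA buffer (pH 10.5), 0 °C
Reagents that add atoms: potassium peroxymonosulfate, KHSO5, [K+].[O-]S(=O)(=O)OO
Why: In the Shi epoxidation the dioxirane of the L-fructose-derived ketone attacks E-trisubstituted alkenes through the spiro transition state and should give the (S,S)-oxiranes at C6–C7 and C18–C19 and the (S)-oxiranes at C3 and C22. The tetrasubstituted vinylsilanes offer no free quadrant for this approach and are shielded by SiMe3, so they should stay. Four events of the same sense should also raise the enantiopurity of the major C2-symmetric diastereomer by statistical amplification.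

Step 6
Reactants: 10 (3S,6S,7S,18S,19S,22S)-2,3:6,7:18,19:22,23-tetraepoxide of 9
Product: 12 C2-symmetric tetracyclic diol (3S,6S,7S,18S,19S,22S), via bis(trimethylsilyl) ether 11 (not isolated)
Conditions: Me3SiOTf (0.3 equiv), 2,6-di-tert-butyl-4-methylpyridine (0.6 equiv), CH2Cl2 (high dilution), −78 °C; then K2CO3 (cat.), MeOH, 0 °C
Reagents that add atoms: none
Why: Proposed new method: a two-directional epoxonium relay ended by ipso attack of a tetrasubstituted vinylsilane, whose closest known reaction types are the silyl-triflate-promoted tandem oxa-/carbacyclisation of 1,5-diepoxides that carry an alkene, allylsilane, propargylsilane or silyl enol ether terminator, the two-directional epoxide-initiated tetracyclisation of C2-symmetric polyenes, and the vinylsilane-terminated cation cyclisation. In each half Me3Si+ binds the terminal oxirane, the oxygen of the C6–C7 (C18–C19) oxirane opens it at the tertiary carbon C2 (C23), and the bicyclic epoxonium ion so formed is opened at its tertiary carbon C6 (C19) by C11 (C14) of the vinylsilane. Rings A and D thus arise by a net 7-endo opening of the terminal oxirane by the oxygen that stays on C7 (C18), and rings B and C by a 6-endo opening of the inner oxirane through a chair-like transition state. All stereocentres are relayed from 10: C3 and C22 keep their C–O bond (retention, S), C7 and C18 keep theirs (retention, S), and C6 and C19 are inverted by backside attack, which with oxiranes derived from E-alkenes can only give the trans ring fusion (6S,7S,18S,19S). The position of the new alkene, the selectivity that a proton-terminated version lacks, is secured by silicon, because in the Z-vinylsilane the C–Si bond is cis to C9, becomes axial in the chair and lies parallel to the empty orbital at C10 (C15), so that loss of Me3Si+ from the beta-silyl cation should outrun loss of any proton and the double bond can only appear at C10=C11 (C14=C15). Should a proton be lost instead, an allylsilane results whose protodesilylation moves the double bond to the same place, so that all exits converge. The Me3Si+ that leaves C11 opens the next terminal oxirane, so the step is a net isomerisation of 10 into 11 that needs only catalytic promoter and sets free no Brønsted acid that could shift the alkenes or cleave the tertiary ethers. The endo over exo selectivity of both openings rests on the tertiary character of C2 and C6, high dilution and the hindered pyridine guard against intermolecular attack and protodesilylation, and methanolysis of 11 then gives 12.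

Step 7
Reactants: 12 C2-symmetric tetracyclic diol (3S,6S,7S,18S,19S,22S)
Product: 13 C2-symmetric tetracyclic 3,22-diketone (6S,7S,18S,19S)
Conditions: Dess–Martin periodinane (2.5 equiv), CH2Cl2, 20 °C
Reagents that add atoms: none
Why: Dess–Martin oxidation converts two hindered secondary alcohols under nearly neutral conditions that leave the alkenes and the tertiary ethers alone. No stereocentre is alpha to the new ketones (C2 is quaternary, C4 is CH2), and the step erases the carbinol configuration that the relay delivers with the wrong sense for 15.

Step 8
Reactants: 13 C2-symmetric tetracyclic 3,22-diketone (6S,7S,18S,19S)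
Product: 15 target, via catecholborate ester 14 (not isolated)
Conditions: (S)-2-methyl-CBS-oxazaborolidine (0.2 equiv), catecholborane (1.0 equiv, slow addition), toluene, −40 °C; then H2O
Reagents that add atoms: none
Why: In this Corey–Bakshi–Shibata reduction limited to one equivalent of hydride the two carbonyl groups of 13 are homotopic, so reduction of either gives the same compound, and unreacted 13 is recycled. The (S)-catalyst distinguishes the large C(CH3)2O side from the CH2 side and delivers hydride to the Si face to set (22R). This is also the ring face opposite to the axial C19 methyl, so catalyst and substrate should be matched, and catecholborane leaves the tetrasubstituted alkenes alone.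

## Compound list

1 | geranyl bromide, (2E)-1-bromo-3,7-dimethylocta-2,6-diene | CC(C)=CCC/C(C)=C/CBr | starting material
2 | 1-(trimethylsilyl)propyne | CC#C[Si](C)(C)C | starting material
3 | [3-(trimethylsilyl)prop-2-yn-1-yl]lithium | [Li]CC#C[Si](C)(C)C | intermediate
4 | (E)-(6,10-dimethylundeca-5,9-dien-1-yn-1-yl)trimethylsilane | CC(C)=CCC/C(C)=C/CCC#C[Si](C)(C)C | intermediate
5 | [(1Z,5E)-2,6,10-trimethyl-1-(trimethylsilyl)undeca-1,5,9-trien-1-yl]magnesium bromide | CC(C)=CCC/C(C)=C/CC/C(C)=C(/[Mg]Br)[Si](C)(C)C | intermediate
6 | [(1E,5E)-1-iodo-2,6,10-trimethylundeca-1,5,9-trien-1-yl]trimethylsilane | CC(C)=CCC/C(C)=C/CC/C(C)=C(/I)[Si](C)(C)C | intermediate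
7 | trimethyl[(3Z,7E)-4,8,12-trimethyltrideca-1,3,7,11-tetraen-3-yl]silane | CC(C)=CCC/C(C)=C/CC/C(C)=C(/C=C)[Si](C)(C)C | intermediate
8 | 9-[(3Z,7E)-4,8,12-trimethyl-3-(trimethylsilyl)trideca-3,7,11-trien-1-yl]-9-borabicyclo[3.3.1]nonane | CC(C)=CCC/C(C)=C/CC/C(C)=C(/CCB1C2CCCC1CCC2)[Si](C)(C)C | intermediate
9 | (6E,10Z,14Z,18E)-11,14-bis(trimethylsilyl)squalene, 2,6,10,15,19,23-hexamethyl-11,14-bis(trimethylsilyl)tetracosa-2,6,10,14,18,22-hexaene | CC(C)=CCC/C(C)=C/CC/C(C)=C(/CC/C([Si](C)(C)C)=C(\C)CC/C=C(\C)CCC=C(C)C)[Si](C)(C)C | intermediate
10 | (3S,6S,7S,18S,19S,22S)-2,3:6,7:18,19:22,23-tetraepoxide of 9 | CC1(C)O[C@H]1CC[C@]2(C)O[C@H]2CC/C(C)=C(/CC/C([Si](C)(C)C)=C(\C)CC[C@@H]3O[C@@]3(C)CC[C@@H]4OC4(C)C)[Si](C)(C)C | intermediate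
11 | 3,22-bis(trimethylsilyl) ether of 12 | CC1=C(CCC2=C(C)CC[C@@H]3OC(C)(C)[C@@H](O[Si](C)(C)C)CC[C@@]23C)[C@]2(C)CC[C@H](O[Si](C)(C)C)C(C)(C)O[C@H]2CC1 | intermediate
12 | C2-symmetric tetracyclic diol (3S,6S,7S,18S,19S,22S), both hydroxyls trans to the neighbouring angular methyl | CC1=C(CCC2=C(C)CC[C@@H]3OC(C)(C)[C@@H](O)CC[C@@]23C)[C@]2(C)CC[C@H](O)C(C)(C)O[C@H]2CC1 | intermediate
13 | C2-symmetric tetracyclic 3,22-diketone (6S,7S,18S,19S) | CC1=C(CCC2=C(C)CC[C@@H]3OC(C)(C)C(=O)CC[C@@]23C)[C@]2(C)CCC(=O)C(C)(C)O[C@H]2CC1 | intermediate
14 | 22-O-(1,3,2-benzodioxaborol-2-yl) derivative of 15 | CC1=C(CCC2=C(C)CC[C@@H]3OC(C)(C)[C@H](OB4Oc5ccccc5O4)CC[C@@]23C)[C@]2(C)CCC(=O)C(C)(C)O[C@H]2CC1 | intermediate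
15 | target (6S,7S,18S,19S,22R) | CC1=C(CCC2=C(C)CC[C@@H]3OC(C)(C)[C@H](O)CC[C@@]23C)[C@]2(C)CCC(=O)C(C)(C)O[C@H]2CC1 | target

## Step count and least certain steps

Total step count: 8. Longest linear sequence: 8 steps (1, 4, 6, 7, 9, 10, 12, 13, 15). Iodide 6 is used twice, in steps 3 and 4.

**Step 6 (key step, proposed new method).**
- Most likely failure: steric retardation of the ipso attack. C11 carries SiMe3 and C12 and must bond to the tertiary C6, so the epoxonium ions may collapse first, by hydride shift, by exo opening to five-membered ethers or by capture of triflate.
- Other failures: protodesilylation by adventitious acid, and a stall after only one of the two relays.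
- Fallback with known chemistry, from 10 back to 11: silicon is kept only for its first job, the shielding of the central alkenes in step 5, and is then removed. Fluoride-induced protodesilylation of the alkenylsilanes (Bu4NF, wet DMSO, 80 °C; retention of geometry, non-acidic medium that trisubstituted oxiranes tolerate) would give (3S,6S,7S,18S,19S,22S)-squalene tetraepoxide F1.
- F1 is then exposed to stoichiometric Me3SiOTf and 2,6-di-tert-butyl-4-methylpyridine in CH2Cl2 at −78 °C. This is the alkene-terminated tandem oxa-/carbacyclisation, a known reaction type that ends by proton loss, and it leads to 11.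
- Price: proton loss is not regioselective, so the wanted alkene isomer would have to be separated on silica impregnated with AgNO3.

**Step 5.**
- Most likely failure: competing epoxidation of the vinylsilanes, which are electron-rich although crowded.
- Also possible: incomplete fourfold conversion of a very lipophilic substrate in the aqueous medium, with a build-up of partly oxidised material and of minor diastereomers.
- Fallback, from 6 back to 10: the oxiranes are installed before the union, while the central alkene is deactivated by iodine as well as shielded by silicon. Shi epoxidation of 6 with the same ketone would give the (3S,6S,7S)-diepoxy iodide F2.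
- Stille coupling of F2 with tributyl(vinyl)stannane (Pd(PPh3)4, CuI, DMF), which tolerates oxiranes, would give the diepoxy diene F3. 9-BBN-H would convert F3 into the borane F4, and Suzuki–Miyaura coupling of F4 with a second portion of F2 under the conditions of step 4 would give 10.

**Step 2.**
- Most likely failure: E/Z isomerisation of the alpha-silyl vinylmagnesium species before the quench, or slow carbomagnesiation that forces long reaction times and so favours this isomerisation.
- Consequence: the wrong geometry places silicon equatorial in the chair of step 6 and slows its loss.
- Fallback, from 4 back to 6: the configurationally labile C–Mg bond is replaced by stable C–B bonds. Syn-diboration of 4 with bis(pinacolato)diboron and Pt(PPh3)4 in toluene at 80 °C would give the vicinal diboryl vinylsilane F5.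
- Site-selective Suzuki–Miyaura methylation of F5 with MeI (Pd(PPh3)4, K2CO3, DMF/H2O) at the less hindered C10–B bond would give the geminal silyl boronate F6. Iodo-deboronation of F6 (NaOH, then I2, retention) would give 6.

**Step 8.**
- Most likely failure: over-reduction and incomplete conversion side by side, because the two carbonyl groups are remote and react independently.
- Also possible: erosion of face selectivity if the ring conformation opposes the catalyst.
- Fallback, from 13 back to 15: stereocontrol is separated from desymmetrisation. Exhaustive reduction of 13 with excess catecholborane and the same catalyst would give the C2-symmetric (3R,22R)-diol F7, whose purity can be secured on a symmetric compound. One equivalent of Dess–Martin periodinane would then oxidise one of its two homotopic carbinols to give 15, and both F7 and 13 can be recycled.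

## Further compounds

F1 | step 6 | (3S,6S,7S,18S,19S,22S)-squalene 2,3:6,7:18,19:22,23-tetraepoxide | CC1(C)O[C@H]1CC[C@]2(C)O[C@H]2CC/C(C)=C/CC/C=C(\C)CC[C@@H]3O[C@@]3(C)CC[C@@H]4OC4(C)C
F2 | step 5 | (3S,6S,7S)-2,3:6,7-diepoxide of iodide 6 | CC1(C)O[C@H]1CC[C@]2(C)O[C@H]2CC/C(C)=C(/I)[Si](C)(C)C
F3 | step 5 | (3S,6S,7S)-2,3:6,7-diepoxide of diene 7 | CC1(C)O[C@H]1CC[C@]2(C)O[C@H]2CC/C(C)=C(/C=C)[Si](C)(C)C
F4 | step 5 | B-alkyl-9-BBN adduct of F3 (boron on C13) | CC1(C)O[C@H]1CC[C@]2(C)O[C@H]2CC/C(C)=C(/CCB3C4CCCC3CCC4)[Si](C)(C)C
F5 | step 2 | syn-10,11-bis(pinacolboryl) adduct of 4 (vicinal diboryl vinylsilane) | CC(C)=CCC/C(C)=C/CC/C(B1OC(C)(C)C(C)(C)O1)=C(/B1OC(C)(C)C(C)(C)O1)[Si](C)(C)C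
F6 | step 2 | geminal silyl pinacolboronate, boron in place of the iodine of 6 | CC(C)=CCC/C(C)=C/CC/C(C)=C(/B1OC(C)(C)C(C)(C)O1)[Si](C)(C)C
F7 | step 8 | C2-symmetric tetracyclic diol (3R,6S,7S,18S,19S,22R) | CC1=C(CCC2=C(C)CC[C@@H]3OC(C)(C)[C@H](O)CC[C@@]23C)[C@]2(C)CC[C@@H](O)C(C)(C)O[C@H]2CC1
A1 | alternative 1 | (5aS,9aS)-6-(bromomethyl)-2,2,5a,7-tetramethyl-4,5,5a,8,9,9a-hexahydro-1-benzoxepin-3(2H)-one | CC1=C(CBr)[C@]2(C)CCC(=O)C(C)(C)O[C@H]2CC1
A2 | alternative 2 | bis(oxepanone) tetraene, seco at C10=C11 and C14=C15 | C=C(C)CC[C@@H]1OC(C)(C)C(=O)CC[C@@]1(C)C(=C)CCC(=C)[C@]2(C)CCC(=O)C(C)(C)O[C@H]2CCC(C)=C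
A3 | alternative 3 | achiral bis(vinyl ether) bis(diene), seco at C6–C7, C8–C9, C16–C17 and C18–C19 | C=C(C)/C(CC/C(C(C)=C)=C(/C)CCC(=O)C(C)(C)OC=C)=C(/CCC(=O)C(C)(C)OC=C)C
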